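## Analysis of the target

The target (compound 13) is 3,5-dibromo-2-(2,3,5-tribromo-4-hydroxyphenoxy)benzene-1,4-diol, C12H5Br5O4: two benzene rings joined through one oxygen, with no side chain and no further ring. Ring A is numbered C1 (OH), C2 (ether O), C3 (Br), C4 (OH), C5 (Br), C6 (H); ring B is numbered C1' (ether O), C2' (Br), C3' (Br), C4' (OH), C5' (Br), C6' (H). There is no stereocentre, and the ether axis, which has only three ortho substituents of moderate size, is assumed to rotate freely, so no stereochemical relation has to be set. The sensitive groups are the hydroquinone of ring A (C1 and C4 hydroxyls para to each other), which oxidises easily to a bromoquinone, and the five aryl bromides, which rule out hydrogenolysis and organolithium chemistry late in the route. The difficulty is regiochemical: ten of the twelve ring carbons carry a heteroatom, the ether oxygen sits between C1–O and C3–Br on ring A and C2'–Br on ring B, and the C2' bromine is meta to the C4' oxygen, so no phenol-directed bromination can place it. The strategy rests on ring B, where C3' and C5' are ortho and para to C2'. A nitrogen at C2' can therefore serve three times: as a nitro group it activates C1' for ether formation, as an amino group it steers bromine to C3' and C5', and as a diazonium group it is exchanged for the C2' bromine.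

## Retrosynthetic reasoning

**13 to 11.** The three O–H bonds are traced back to O–CH3 bonds, giving trimethyl ether 11. Free phenols would leave ring A oxidisable throughout, would compete as nucleophiles in the ether formation and would be brominated without control. Methyl ethers are the smallest groups that survive base, iron, bromine and diazotisation. The forward step must cleave all three ethers with a Lewis acid without touching the diaryl ether or the C–Br bonds.

**11 to 9.** The C2'–Br bond is cut and replaced by C2'–N, giving aniline 9, with diazonium salt 10 as the link. C2' is the one brominated carbon that electrophilic substitution would not choose, because it is meta to the C4' oxygen. An amino group is the only substituent that can direct the other brominations and then be exchanged for bromine. The forward step is a Sandmeyer bromination on an aniline flanked by Br and OAr.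

**9 to 8 and 4.** The C3'–Br and C5'–Br bonds are cut together, giving amino diaryl ether 8 and bromine (4). Both carbons are ortho or para to the nitrogen and ortho to the C4' methoxy group, so the two strongest donors of the molecule point at the same two sites. The forward reaction must stop at two bromines on ring B and leave C6' and the open C6 of ring A alone.

**8 to 7.** The amino group is traced back to the nitro group of 7. This is a change of oxidation level only, but it is what allows the same nitrogen to serve the ether formation. The forward reduction must spare the aryl bromides.

**7 to 5 and 6.** The C1'–O bond is cut, giving phenol 5 and fluoronitroarene 6. The cut is made on the ring B side because C1' can carry an ortho nitro group and a fluoride leaving group. The C2 carbon of ring A, flanked by two donors, offers no handle for nucleophilic substitution. The disconnection is convergent and puts all ring A substituents on a monocyclic phenol. The forward SNAr must accept a phenoxide with two ortho substituents.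

**5 to 3 and 4.** The two C–Br bonds of ring A (C3–Br and C5–Br of the target) are cut, giving phenol 3. In 3 the free hydroxyl directs bromine (4) to its para and its open ortho position, which are exactly these carbons. The third open carbon is meta to the hydroxyl and becomes C6 of the target.

**3 to 1.** The aryl C–O bond of 3 is traced back to the aryl–CHO bond of aldehyde 1 through formate 2, a Baeyer–Villiger oxygen insertion. Aldehyde 1 is an inexpensive arene that already has the two methoxy groups in the para relation of ring A.

## Alternatives that were turned down

**Alternative 1:** Ring A is not taken from an arene but built around its oxygens. The disconnection opens ring A at C4–C5 and leads back to the racemic 4-vinylcyclobutenone A2, which would be assembled from dimethyl squarate A3 and the complete ring B aryloxy group. In the forward key step A2 is heated, the four-membered ring opens to a dienyl ketene, and 6-pi electrocyclisation followed by enolisation gives phenol A1. A1 has the C4 hydroxyl, the C3 bromine, the C2 aryloxy group and the C1 methoxy group in place. Bromination ortho to the new hydroxyl (C5) and demethylation would finish the synthesis.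
- For it: the positions of the ring A substituents follow from connectivity and not from the selectivity of an aromatic substitution. On this point it is stronger than the chosen route, which relies on the directing power of the hydroxyl of 3.
- Against it: A2 must already carry the 2,3,5-tribromo-4-methoxyphenoxy group, so the hard problem, the C2' bromine of ring B, is left unsolved and moved into a building block.
- Against it: the brominated, aryloxy-substituted cyclobutenone needs several steps of regioselective addition and substitution on A3, where a bromine on the ring is itself a leaving group.
- Comparison: the chosen route makes ring A in two steps from a commercial arene and spends its effort on ring B, where the real selectivity problem lies.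

**Alternative 2:** Both phenolic C–O bonds para to the ether bridge substituents (C4–O and C4'–O) are traced back to aryl–CHO bonds. The bis-aldehyde diaryl ether A5 would come from one SNAr between two commercial benzaldehydes, with the C2' bromine bought in. In the forward key step a peracid inserts oxygen into both aryl–formyl bonds and basic methanolysis cleaves the two formates to give bisphenol A4. A fourfold bromination ortho to the two new hydroxyls and one demethylation would complete the target.
- For it: about four steps from cheap materials, a very activated SNAr (fluoride para to a formyl group), and the C2' bromine present from the start. It is clearly stronger than the chosen route in step count and convergence.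
- Against it: the ring B aldehyde of A5 is para to an aryloxy group and meta to bromine. Its aryl group migrates poorly, so hydride migration to the carboxylic acid competes in the twofold oxidation.
- Against it: the closing bromination must place four bromines and no more. Two of them go into flanked positions (C3 between OH and OAr, C3' between OH and Br). The 4-methoxyphenol ring of A4 is a hydroquinone monoether that bromine oxidises to a quinone, and C6 remains open to over-bromination.
- Comparison: a mixture of tri-, tetra- and pentabromides from that step would be hard to separate. The chosen route is longer, but each bromine is placed under a dominant director on an intermediate that can be purified.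

**Alternative 3:** Ring B is introduced as a cyclohexene and aromatised late. The O–C1' and C2'–Br bonds are cut together, leading to phenol 5 and the alkene 1,4-dioxaspiro[4.5]dec-7-ene A7. In the forward key step an N-bromoimide converts the alkene into a bromonium ion, which the hydroxyl of 5 opens anti to give the racemic trans bromo ether A6. Ketal removal, two further brominations and dehydrogenation to the phenol would follow.
- For it: the ether bond forms at an sp3 carbon under mild conditions with no demand on aromatic activation, and oxygen and bromine are placed on neighbouring carbons in one operation. On that point it is as strong as or stronger than the SNAr of the chosen route.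
- Against it: the two alkene carbons of A7 are both secondary and nearly equivalent, so the direction of opening is poorly controlled. The flanked hydroxyl of 5 is a weak nucleophile for an intermolecular bromoetherification, and the open ring position of 5 can itself be brominated.
- Against it: once the ketal of A6 is removed, the C2' bromine is beta to the carbonyl and is lost by elimination during aromatisation. Two more bromines and four oxidation equivalents are still needed, and the two stereocentres that were set are destroyed.
- Comparison: the chosen route keeps ring B aromatic throughout and converts a robust C–N bond into the C2'–Br bond only at the end.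

Key step: step 5

## Route

Step 1
Reactants: 1 2,5-dimethoxybenzaldehyde
Product: 3 2,5-dimethoxyphenol, via 2,5-dimethoxyphenyl formate 2 (not isolated)
Conditions: mCPBA, CH2Cl2, 0 °C to rt; aq. NaHCO3 wash; then K2CO3 (cat.), MeOH, rt
Reagents that add atoms: mCPBA (3-chloroperoxybenzoic acid), O=C(OO)c1cccc(Cl)c1
Why: Baeyer–Villiger (Dakin-type) oxidation of an electron-rich benzaldehyde: the aryl group, activated by the ortho methoxy group, migrates in the peracid adduct to give formate 2, and carbonate-catalysed methanolysis should release phenol 3; no other oxidisable group is present.

Step 2
Reactants: 3 2,5-dimethoxyphenol; 4 bromine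
Product: 5 4,6-dibromo-2,5-dimethoxyphenol
Conditions: Br2 (2.05 equiv), CH2Cl2, 0 °C to rt
Reagents that add atoms: bromine (4), BrBr
Why: Electrophilic aromatic bromination directed by the free hydroxyl: the first bromine should enter para to OH (C4, also ortho to the C5 methoxy group) and the second ortho to OH at C6, which the C5 methoxy group activates as well, whereas C3 is meta to the hydroxyl and activated by one methoxy group only.

Step 3
Reactants: 5 4,6-dibromo-2,5-dimethoxyphenol; 6 4-fluoro-3-nitroanisole
Product: 7 1,3-dibromo-2,5-dimethoxy-4-(4-methoxy-2-nitrophenoxy)benzene
Conditions: Cs2CO3, DMSO, 90 °C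
Reagents that add atoms: none
Why: SNAr through a Meisenheimer adduct: the ortho nitro group stabilises the anionic adduct and fluoride is the best leaving group for this mechanism; the poorly solvated caesium phenoxide in DMSO should offset the two ortho substituents of 5, whose own aryl bromides are not activated.

Step 4
Reactants: 7 1,3-dibromo-2,5-dimethoxy-4-(4-methoxy-2-nitrophenoxy)benzene
Product: 8 2-(4,6-dibromo-2,5-dimethoxyphenoxy)-5-methoxyaniline
Conditions: Fe powder, NH4Cl, EtOH/H2O, 80 °C
Reagents that add atoms: none
Why: Béchamp-type reduction with iron in a near-neutral medium should reduce nitro to amino by electron transfer and leave the aryl bromides and the ether bond untouched, which catalytic hydrogenation would not guarantee.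

Step 5
Reactants: 8 2-(4,6-dibromo-2,5-dimethoxyphenoxy)-5-methoxyaniline; 4 bromine
Product: 9 2,4-dibromo-6-(4,6-dibromo-2,5-dimethoxyphenoxy)-3-methoxyaniline
Conditions: Br2 (2.05 equiv, slow addition), NaOAc, AcOH/CH2Cl2, 0 °C to rt
Reagents that add atoms: bromine (4), BrBr
Why: Electrophilic aromatic substitution: bromine attacks the aniline ring of 8 and each arenium ion is stabilised by donation from the nitrogen lone pair, loss of a proton restoring the ring. The closest known reaction type is the ortho/para polybromination of anilines with Br2 in acetate-buffered acetic acid. The first bromine is expected para to nitrogen at C5' and the second at the remaining ortho position C3'; both carbons are also ortho to the C4' methoxy group, so the two donors reinforce each other. C6' is meta to nitrogen and to the methoxy group and is activated only by the diaryl ether oxygen, so it should stay free with two equivalents. Ring A has one open carbon, C6, on a ring that carries two bromines and a C4 methoxy group twisted out of conjugation; it is far less nucleophilic than the aminoarene, which settles the choice between the rings. Acetate removes HBr so that the amine is not tied up as its salt before the second, more hindered substitution. No ring is closed and no stereocentre is formed.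

Step 6
Reactants: 9 2,4-dibromo-6-(4,6-dibromo-2,5-dimethoxyphenoxy)-3-methoxyaniline
Product: 11 1,3-dibromo-2,5-dimethoxy-4-(2,3,5-tribromo-4-methoxyphenoxy)benzene, via arenediazonium bromide 10 (not isolated)
Conditions: t-BuONO, CuBr2, MeCN, 0 to 60 °C
Reagents that add atoms: CuBr2 (copper dibromide), Br[Cu]Br
Why: Sandmeyer bromination under aprotic conditions: the alkyl nitrite converts the amine into diazonium ion 10, electron transfer from monovalent copper formed in the flask releases N2 and an aryl radical that takes bromine from CuBr2; both ortho positions and the para position of the aniline are already substituted, so ring bromination by divalent copper bromide cannot compete.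

Step 7
Reactants: 11 1,3-dibromo-2,5-dimethoxy-4-(2,3,5-tribromo-4-methoxyphenoxy)benzene
Product: 13 3,5-dibromo-2-(2,3,5-tribromo-4-hydroxyphenoxy)benzene-1,4-diol (CNP0084224.0), via tris(dibromoboryl) ether 12 (not isolated)
Conditions: BBr3 (excess), CH2Cl2, −78 °C to rt; then H2O, aq. Na2S2O4 wash under argon
Reagents that add atoms: none
Why: Lewis acid-mediated ether cleavage: BBr3 coordinates each methoxy oxygen and bromide attacks the methyl group by SN2 to give aryloxyborane 12 and bromomethane, and hydrolysis should free the three phenols; the diaryl ether, which has no sp3 carbon on oxygen, and the aryl bromides are inert, and the reductive work-up protects the ring A hydroquinone from air.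

## Compound list

1 | 2,5-dimethoxybenzaldehyde | COc1ccc(OC)c(C=O)c1 | starting material
2 | 2,5-dimethoxyphenyl formate | COc1ccc(OC)c(OC=O)c1 | intermediate (not isolated)
3 | 2,5-dimethoxyphenol | COc1ccc(OC)c(O)c1 | intermediate
4 | bromine | BrBr | starting material
5 | 4,6-dibromo-2,5-dimethoxyphenol | COc1cc(Br)c(OC)c(Br)c1O | intermediate
6 | 4-fluoro-3-nitroanisole (1-fluoro-4-methoxy-2-nitrobenzene) | COc1ccc(F)c([N+](=O)[O-])c1 | starting material
7 | 1,3-dibromo-2,5-dimethoxy-4-(4-methoxy-2-nitrophenoxy)benzene | COc1cc(Br)c(OC)c(Br)c1Oc1ccc(OC)cc1[N+](=O)[O-] | intermediate
8 | 2-(4,6-dibromo-2,5-dimethoxyphenoxy)-5-methoxyaniline | COc1cc(Br)c(OC)c(Br)c1Oc1ccc(OC)cc1N | intermediate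
9 | 2,4-dibromo-6-(4,6-dibromo-2,5-dimethoxyphenoxy)-3-methoxyaniline | COc1cc(Br)c(OC)c(Br)c1Oc1cc(Br)c(OC)c(Br)c1N | intermediate
10 | 2,4-dibromo-6-(4,6-dibromo-2,5-dimethoxyphenoxy)-3-methoxybenzenediazonium bromide | COc1cc(Br)c(OC)c(Br)c1Oc1cc(Br)c(OC)c(Br)c1[N+]#N.[Br-] | intermediate (not isolated)
11 | 1,3-dibromo-2,5-dimethoxy-4-(2,3,5-tribromo-4-methoxyphenoxy)benzene | COc1cc(Br)c(OC)c(Br)c1Oc1cc(Br)c(OC)c(Br)c1Br | intermediate
12 | tris(O-dibromoboryl) derivative of 13 (each of the three phenol oxygens carries a BBr2 group) | BrB(Br)Oc1cc(Br)c(OB(Br)Br)c(Br)c1Oc1cc(Br)c(OB(Br)Br)c(Br)c1Br | intermediate (not isolated)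
13 | 3,5-dibromo-2-(2,3,5-tribromo-4-hydroxyphenoxy)benzene-1,4-diol | Oc1cc(Br)c(O)c(Br)c1Oc1cc(Br)c(O)c(Br)c1Br | target

## Step count and least certain steps

Total step count: 7. Longest linear sequence: 7 steps (1 to 13); compounds 4 and 6 are purchased and enter in steps 2, 5 and 3. Phenol 3 is itself a commercial compound, and buying it would shorten the sequence to 6 steps.

**Step 5 (key step).** The most likely failures are a third bromination (at C6' or at C6 of ring A) where bromine is locally in excess, oxidation of the electron-rich aminoarene by bromine, and stalling after the para substitution because the second site lies between NH2 and OMe. The fallback sets out from 6, uses 5 from the main route and returns at 9. It brings the C5' bromine in with the electrophile, so that only one bromination is asked of the amine: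
- 6 is brominated with N-bromosuccinimide in H2SO4 at the position ortho to the methoxy group and para to the nitro group, giving 1-bromo-5-fluoro-2-methoxy-4-nitrobenzene F1.
- SNAr of 5 on F1 (Cs2CO3, DMSO) gives 1,3-dibromo-4-(5-bromo-4-methoxy-2-nitrophenoxy)-2,5-dimethoxybenzene F2; fluoride ortho to nitro should leave far faster than bromide para to it.
- Fe/NH4Cl reduces F2 to 4-bromo-2-(4,6-dibromo-2,5-dimethoxyphenoxy)-5-methoxyaniline F3.
- One equivalent of 4 (NaOAc, AcOH) then has a single strongly activated position left, C3', and gives 9.

**Step 3.** The substitution may be slow, because the phenoxide of 5 is flanked by OMe and Br and is a weak nucleophile, while the para methoxy group of 6 lowers the electrophilicity of the C–F carbon. Prolonged heating then leads to decomposition. The fallback sets out from 5 and returns at 7, replacing SNAr by metal-free O-arylation with a diaryliodonium salt: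
- 4-iodo-3-nitroanisole F4 is oxidised with mCPBA and TsOH·H2O in MeCN, and the trivalent iodine intermediate is captured by 1,3,5-trimethoxybenzene to give (4-methoxy-2-nitrophenyl)(2,4,6-trimethoxyphenyl)iodonium tosylate F5.
- 5 with K2CO3 in MeCN at 40 °C is then arylated by F5. Ligand coupling at iodine transfers the electron-poor nitroaryl group and not the trimethoxyphenyl group, tolerates ortho substituents on both partners, and gives 7.

**Step 6.** The diazonium group of 10 sits between Br and OAr. Hydrogen abstraction from the solvent by the aryl radical (loss of nitrogen without bromine) or attack of the radical on ring A across the ether bridge may compete with bromine transfer. The fallback sets out from 9 and returns at 11, replacing the radical pathway by an ionic one through an isolable triazene: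
- 9 is diazotised with NaNO2 and aqueous HBr in MeCN at 0 °C to 10, which is trapped with pyrrolidine and K2CO3 as 1-{(E)-[2,4-dibromo-6-(4,6-dibromo-2,5-dimethoxyphenoxy)-3-methoxyphenyl]diazenyl}pyrrolidine F6.
- Heating F6 with bromotrimethylsilane in MeCN at 60 °C regenerates the diazonium ion as a tight ion pair with bromide and should give 11.

**Step 7.** Cleavage of the three ethers may be incomplete while the ring A hydroquinone is partly oxidised by air during work-up, which would give a mixture of partially methylated phenols and quinone that is hard to separate. The fallback sets out from 11 and returns at 13, unmasking ring A oxidatively and separately: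
- (NH4)2Ce(NO3)6 in MeCN/H2O at 0 °C oxidises the para-dimethoxy ring A (tetravalent cerium, oxidative demethylation) to 3,5-dibromo-2-(2,3,5-tribromo-4-methoxyphenoxy)cyclohexa-2,5-diene-1,4-dione F7, a stable quinone that can be purified; the less electron-rich ring B is not oxidised.
- Na2S2O4 in EtOAc/H2O reduces F7 to 3,5-dibromo-2-(2,3,5-tribromo-4-methoxyphenoxy)benzene-1,4-diol F8.
- BBr3 in CH2Cl2 then has only the one methyl ether of ring B, flanked by two bromines, to cleave, and gives 13 after the same reductive work-up.

## Further compounds

F1 | step 5 | 1-bromo-5-fluoro-2-methoxy-4-nitrobenzene | COc1cc([N+](=O)[O-])c(F)cc1Br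
F2 | step 5 | 1,3-dibromo-4-(5-bromo-4-methoxy-2-nitrophenoxy)-2,5-dimethoxybenzene | COc1cc(Br)c(OC)c(Br)c1Oc1cc(Br)c(OC)cc1[N+](=O)[O-]
F3 | step 5 | 4-bromo-2-(4,6-dibromo-2,5-dimethoxyphenoxy)-5-methoxyaniline | COc1cc(Br)c(OC)c(Br)c1Oc1cc(Br)c(OC)cc1N
F4 | step 3 | 4-iodo-3-nitroanisole (1-iodo-4-methoxy-2-nitrobenzene) | COc1ccc(I)c([N+](=O)[O-])c1
F5 | step 3 | (4-methoxy-2-nitrophenyl)(2,4,6-trimethoxyphenyl)iodonium tosylate | COc1ccc([I+]c2c(OC)cc(OC)cc2OC)c([N+](=O)[O-])c1.Cc1ccc(S(=O)(=O)[O-])cc1
F6 | step 6 | 1-{(E)-[2,4-dibromo-6-(4,6-dibromo-2,5-dimethoxyphenoxy)-3-methoxyphenyl]diazenyl}pyrrolidine | COc1cc(Br)c(OC)c(Br)c1Oc1cc(Br)c(OC)c(Br)c1/N=N/N1CCCC1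
F7 | step 7 | 3,5-dibromo-2-(2,3,5-tribromo-4-methoxyphenoxy)cyclohexa-2,5-diene-1,4-dione | O=C1C=C(Br)C(=O)C(Br)=C1Oc1cc(Br)c(OC)c(Br)c1Br
F8 | step 7 | 3,5-dibromo-2-(2,3,5-tribromo-4-methoxyphenoxy)benzene-1,4-diol | Oc1cc(Br)c(O)c(Br)c1Oc1cc(Br)c(OC)c(Br)c1Br
A1 | alternative 1 | 2-bromo-4-methoxy-3-(2,3,5-tribromo-4-methoxyphenoxy)phenol | COc1ccc(O)c(Br)c1Oc1cc(Br)c(OC)c(Br)c1Br
A2 | alternative 1 | racemic 2-bromo-4-methoxy-3-(2,3,5-tribromo-4-methoxyphenoxy)-4-vinylcyclobut-2-en-1-one | C=CC1(OC)C(Oc2cc(Br)c(OC)c(Br)c2Br)=C(Br)C1=O
A3 | alternative 1 | dimethyl squarate (3,4-dimethoxycyclobut-3-ene-1,2-dione) | COC1=C(OC)C(=O)C1=O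
A4 | alternative 2 | 3-(2-bromo-4-hydroxyphenoxy)-4-methoxyphenol | COc1ccc(O)cc1Oc1ccc(O)cc1Br
A5 | alternative 2 | 3-(2-bromo-4-formylphenoxy)-4-methoxybenzaldehyde | COc1ccc(C=O)cc1Oc1ccc(C=O)cc1Br
A6 | alternative 3 | racemic trans-7-bromo-8-(4,6-dibromo-2,5-dimethoxyphenoxy)-1,4-dioxaspiro[4.5]decane | Br[C@@H]1CC2(OCCO2)CC[C@H]1Oc1c(OC)cc(Br)c(OC)c1Br
A7 | alternative 3 | 1,4-dioxaspiro[4.5]dec-7-ene | C1=CCC2(CC1)OCCO2
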